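## Retrosynthetic overview

1. The target is (2S)-5,7-dihydroxy-2-(4-hydroxy-3-methoxyphenyl)-6-prenylchroman-4-one. The last step removes three MOM ethers, and rings A and B are bought as arenes, so the pyranone ring is the only ring made and it is closed last.
2. The pyranone ring is cut at C8a–O1 and C4–C4a: a C4a≡C8a aryne of the A ring plus the alkoxide of an (S)-3-aryl-3-hydroxypropanenitrile. The alkoxide oxygen becomes O1, the nitrile carbon becomes C4, masked as a ketimine until acidic work-up.
3. Enabling feature: O1 (on C8a) and the acyl carbon C4 (on C4a) are ortho neighbours on ring A. C4a is flanked by the C5 oxygen and C8a only by C8–H, so the C5–O bond beside the triple bond sends the O-nucleophile to C8a and the carbanion to C4a. O1 is para to the prenyl carbon C6, so the aryne comes from a mirror-symmetric 4-prenyl-3,5-dioxygenated phenol and the 6- versus 8-prenyl question never arises.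
4. Aryne precursor from resorcinol: MOM protection, lithiation/prenylation between the two ethers, sterically controlled C–H borylation/oxidation para to prenyl, ortho-bromination, retro-Brook silylation/triflation.
5. Nitrile from methyl vanillate: MOM protection, cyanomethyl Claisen condensation, Noyori–Ikariya transfer hydrogenation, which sets C2.

Key step: step 9

Assumption: the facial preference of the (S,S)-TsDPEN–Ru catalyst known for aryl ketones such as benzoylacetonitrile is taken to hold for ketonitrile 13, so that it should deliver the (S)-carbinol.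

## Route

Step 1
Reactants: 1 resorcinol
Product: 2 1,3-bis(methoxymethoxy)benzene
Conditions: NaH, MOMCl, DMF, 0 °C to rt
Reagents that add atoms: chloromethyl methyl ether, COCCl
Why: O-alkylation of the bis-phenoxide by the α-chloro ether (MOM protection) should be clean; no stereocenter is involved.

Step 2
Reactants: 2 1,3-bis(methoxymethoxy)benzene
Product: 4 1,3-bis(methoxymethoxy)-2-(3-methylbut-2-en-1-yl)benzene, via aryllithium 3 (not isolated)
Conditions: n-BuLi, THF, 0 °C to rt; CuI (10 mol %), prenyl bromide, −78 °C to rt
Reagents that add atoms: prenyl bromide (1-bromo-3-methylbut-2-ene), CC(C)=CCBr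
Why: Directed ortho-metalation takes the C–H between the two MOM ethers, and copper-catalysed SN2 allylation of the aryllithium should give the linear prenyl arene.

Step 3
Reactants: 4 1,3-bis(methoxymethoxy)-2-(3-methylbut-2-en-1-yl)benzene
Product: 6 3,5-bis(methoxymethoxy)-4-(3-methylbut-2-en-1-yl)phenol, via arylboronate 5 (not isolated)
Conditions: [Ir(OMe)(cod)]2 (1.5 mol %), dtbpy (3 mol %), B2pin2, THF, 80 °C; then NMO, THF, 50 °C; aq. work-up
Reagents that add atoms: bis(pinacolato)diboron, CC1(C)OB(OC1(C)C)B1OC(C)(C)C(C)(C)O1; N-methylmorpholine N-oxide, C[N+]1([O-])CCOCC1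
Why: Iridium-catalysed C–H borylation is sterically controlled and only the C–H para to prenyl has no ortho substituent; N-oxide oxidation of the aryl boronate (1,2-aryl shift from B to O) should then give the phenol without touching the trisubstituted alkene.

Step 4
Reactants: 6 3,5-bis(methoxymethoxy)-4-(3-methylbut-2-en-1-yl)phenol
Product: 7 2-bromo-3,5-bis(methoxymethoxy)-4-(3-methylbut-2-en-1-yl)phenol
Conditions: NBS (1.0 equiv), CH2Cl2, −78 °C
Reagents that add atoms: N-bromosuccinimide, O=C1CCC(=O)N1Br
Why: Electrophilic aromatic bromination ortho to the free phenol; the para position is blocked by prenyl and the two ortho positions are mirror-equivalent, so only one monobromide can form, and the phloroglucinol-type ring should outrun the alkene at low temperature.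

Step 5
Reactants: 7 2-bromo-3,5-bis(methoxymethoxy)-4-(3-methylbut-2-en-1-yl)phenol
Product: 10 3,5-bis(methoxymethoxy)-4-(3-methylbut-2-en-1-yl)-2-(trimethylsilyl)phenyl trifluoromethanesulfonate, via silyl ether 8 (not isolated), via lithium phenolate 9 (not isolated)
Conditions: HMDS, THF, 70 °C, then evaporation; n-BuLi, THF, −100 to −78 °C; Tf2O, −100 to −78 °C
Reagents that add atoms: hexamethyldisilazane, C[Si](C)(C)N[Si](C)(C)C; triflic anhydride, O=S(=O)(OS(=O)(=O)C(F)(F)F)C(F)(F)F
Why: O-silylation, bromine–lithium exchange and anionic 1,3 O-to-C silyl migration (retro-Brook rearrangement) should give the ortho-silyl phenolate, which is trapped as the triflate — the standard entry to o-silylaryl triflate aryne precursors.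

Step 6
Reactants: 11 methyl vanillate (methyl 4-hydroxy-3-methoxybenzoate)
Product: 12 methyl 3-methoxy-4-(methoxymethoxy)benzoate
Conditions: NaH, MOMCl, DMF, 0 °C to rt
Reagents that add atoms: chloromethyl methyl ether, COCCl
Why: MOM protection of the phenoxide, needed because a free phenol would itself add to the aryne in step 9.

Step 7
Reactants: 12 methyl 3-methoxy-4-(methoxymethoxy)benzoate
Product: 13 3-[3-methoxy-4-(methoxymethoxy)phenyl]-3-oxopropanenitrile
Conditions: MeCN, n-BuLi (2.1 equiv each), THF, −78 °C; then 12, −78 to −40 °C; 1 M aq. HCl quench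
Reagents that add atoms: acetonitrile, CC#N
Why: Claisen-type acylation of lithiated acetonitrile by the ester; the second equivalent of base turns the product into its enolate, which should prevent over-addition.

Step 8
Reactants: 13 3-[3-methoxy-4-(methoxymethoxy)phenyl]-3-oxopropanenitrile
Product: 14 (3S)-3-hydroxy-3-[3-methoxy-4-(methoxymethoxy)phenyl]propanenitrile
Conditions: RuCl[(S,S)-TsDPEN](p-cymene) (1 mol %), HCO2H/Et3N (5:2), 30 °C
Reagents that add atoms: none
Why: Noyori–Ikariya asymmetric transfer hydrogenation of an aryl ketone; the (S,S)-ligand should deliver hydride to the face that gives the (S)-carbinol (future C2), and the MOM ether should survive the buffered formic acid.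

Step 9
Reactants: 14 (3S)-3-hydroxy-3-[3-methoxy-4-(methoxymethoxy)phenyl]propanenitrile; 10 3,5-bis(methoxymethoxy)-4-(3-methylbut-2-en-1-yl)-2-(trimethylsilyl)phenyl trifluoromethanesulfonate
Product: 18 (2S)-5,7-bis(methoxymethoxy)-2-[3-methoxy-4-(methoxymethoxy)phenyl]-6-(3-methylbut-2-en-1-yl)-2,3-dihydro-4H-chromen-4-one, via sodium alkoxide 15 (not isolated), via aryne 16 (not isolated), via ketimine 17 (not isolated)
Conditions: NaH (1.05 equiv), THF, 0 °C; then KF, 18-crown-6, slow addition of 10 (1.2 equiv), THF, 0 °C to rt; then 0.5 M aq. HCl, THF, 0 °C to rt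
Reagents that add atoms: water, O
Why: Proposed new method: the pre-formed alkoxide 15 should add to aryne 16 at the aryne carbon remote from the ring OMOM group (the future C8a), because the electron-withdrawing C–O bond beside the triple bond distorts the aryne and stabilises the carbanion developing on the neighbouring, more hindered carbon (the future C4a); that aryl anion then attacks the tethered nitrile carbon, and the N-metallo ketimine is hydrolysed by dilute acid to the ketone. The closest known reaction type is the fluoride-triggered annulation of arynes with salicylate esters to xanthones (O-nucleophile addition, then acyl trapping of the aryl anion in a new pyranone ring), combined with Parham-type addition of aryl anions to nitriles; new here are an aliphatic chiral alkoxide and a nitrile trap. The pyranone ring closes by C4–C4a bond formation in a 6-exo-dig anionic cyclisation, after the intermolecular C8a–O1 bond. No new stereocenter is formed: C2 comes from 14 with retention because its C–O bond is never broken, and since the carbonyl stays masked as the ketimine while the medium is basic, E1cB ring opening (retro-oxa-Michael) should not scramble it. The step needs regioselective O-attack on the aryne (secured by the OMOM group beside the triple bond on one flank and H on the other) and ring closure faster than protonation of the aryl anion (secured by full deprotonation with NaH, an aprotic medium and slow release of the aryne).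

Step 10
Reactants: 18 (2S)-5,7-bis(methoxymethoxy)-2-[3-methoxy-4-(methoxymethoxy)phenyl]-6-(3-methylbut-2-en-1-yl)-2,3-dihydro-4H-chromen-4-one
Product: 19 (2S)-5,7-dihydroxy-2-(4-hydroxy-3-methoxyphenyl)-6-(3-methylbut-2-en-1-yl)-2,3-dihydro-4H-chromen-4-one
Conditions: 3 M aq. HCl, MeOH, 40 °C
Reagents that add atoms: none
Why: Acid-catalysed acetal solvolysis should remove all three MOM ethers under conditions mild enough for the aryl methyl ether, the prenyl group and the C2 stereocenter, which is configurationally stable in acid.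

## Compound list

1 | resorcinol | Oc1cccc(O)c1 | starting material
2 | 1,3-bis(methoxymethoxy)benzene | COCOc1cccc(OCOC)c1 | intermediate
3 | [2,6-bis(methoxymethoxy)phenyl]lithium | [Li]c1c(OCOC)cccc1OCOC | intermediate
4 | 1,3-bis(methoxymethoxy)-2-(3-methylbut-2-en-1-yl)benzene | COCOc1cccc(OCOC)c1CC=C(C)C | intermediate
5 | 2-[3,5-bis(methoxymethoxy)-4-(3-methylbut-2-en-1-yl)phenyl]-4,4,5,5-tetramethyl-1,3,2-dioxaborolane | COCOc1cc(B2OC(C)(C)C(C)(C)O2)cc(OCOC)c1CC=C(C)C | intermediate
6 | 3,5-bis(methoxymethoxy)-4-(3-methylbut-2-en-1-yl)phenol | COCOc1cc(O)cc(OCOC)c1CC=C(C)C | intermediate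
7 | 2-bromo-3,5-bis(methoxymethoxy)-4-(3-methylbut-2-en-1-yl)phenol | COCOc1cc(O)c(Br)c(OCOC)c1CC=C(C)C | intermediate
8 | [2-bromo-3,5-bis(methoxymethoxy)-4-(3-methylbut-2-en-1-yl)phenoxy]trimethylsilane | COCOc1cc(O[Si](C)(C)C)c(Br)c(OCOC)c1CC=C(C)C | intermediate
9 | lithium 3,5-bis(methoxymethoxy)-4-(3-methylbut-2-en-1-yl)-2-(trimethylsilyl)phenolate | [Li+].[O-]c1cc(OCOC)c(CC=C(C)C)c(OCOC)c1[Si](C)(C)C | intermediate
10 | 3,5-bis(methoxymethoxy)-4-(3-methylbut-2-en-1-yl)-2-(trimethylsilyl)phenyl trifluoromethanesulfonate | COCOc1cc(OS(=O)(=O)C(F)(F)F)c([Si](C)(C)C)c(OCOC)c1CC=C(C)C | intermediate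
11 | methyl vanillate (methyl 4-hydroxy-3-methoxybenzoate) | COC(=O)c1ccc(O)c(OC)c1 | starting material
12 | methyl 3-methoxy-4-(methoxymethoxy)benzoate | COCOc1ccc(C(=O)OC)cc1OC | intermediate
13 | 3-[3-methoxy-4-(methoxymethoxy)phenyl]-3-oxopropanenitrile | COCOc1ccc(C(=O)CC#N)cc1OC | intermediate
14 | (3S)-3-hydroxy-3-[3-methoxy-4-(methoxymethoxy)phenyl]propanenitrile | COCOc1ccc([C@@H](O)CC#N)cc1OC | intermediate
15 | sodium (1S)-2-cyano-1-[3-methoxy-4-(methoxymethoxy)phenyl]ethanolate | COCOc1ccc([C@@H]([O-])CC#N)cc1OC.[Na+] | intermediate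
16 | 1,2-didehydro-3,5-bis(methoxymethoxy)-4-(3-methylbut-2-en-1-yl)benzene (aryne) | COCOC1=C(CC=C(C)C)C(OCOC)=CC#C1 | intermediate
17 | (2S)-5,7-bis(methoxymethoxy)-2-[3-methoxy-4-(methoxymethoxy)phenyl]-6-(3-methylbut-2-en-1-yl)-2,3-dihydro-4H-chromen-4-imine | COCOc1ccc([C@@H]2CC(=N)c3c(cc(OCOC)c(CC=C(C)C)c3OCOC)O2)cc1OC | intermediate
18 | (2S)-5,7-bis(methoxymethoxy)-2-[3-methoxy-4-(methoxymethoxy)phenyl]-6-(3-methylbut-2-en-1-yl)-2,3-dihydro-4H-chromen-4-one | COCOc1ccc([C@@H]2CC(=O)c3c(cc(OCOC)c(CC=C(C)C)c3OCOC)O2)cc1OC | intermediate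
19 | (2S)-5,7-dihydroxy-2-(4-hydroxy-3-methoxyphenyl)-6-(3-methylbut-2-en-1-yl)-2,3-dihydro-4H-chromen-4-one | COc1cc([C@@H]2CC(=O)c3c(cc(O)c(CC=C(C)C)c3O)O2)ccc1O | target

## Step count and risks

Total step count: 10. Longest linear sequence: 7 (steps 1–5, 9, 10); steps 6–8 form the second branch.

Steps most likely to fail:

1. Step 9 (Proposed new method). After the alkoxide has added, the aryl anion may be quenched by proton transfer (from the C3 methylene or adventitious acid) faster than it closes onto the nitrile; the alkoxide may also lose configurational purity by reversible retro-aldol cleavage before it is arylated. Fallback in known chemistry, setting out from ketonitrile 13 and bromophenol 7: transfer hydrogenation of 13 with the (R,R)-TsDPEN catalyst should give (3R)-3-hydroxy-3-[3-methoxy-4-(methoxymethoxy)phenyl]propanenitrile F1. Mitsunobu etherification of F1 with 7 (PPh3, DIAD, toluene, 0 °C) should give, with inversion, (3S)-3-[2-bromo-3,5-bis(methoxymethoxy)-4-(3-methylbut-2-en-1-yl)phenoxy]-3-[3-methoxy-4-(methoxymethoxy)phenyl]propanenitrile F2. Bromine–lithium exchange (t-BuLi, 2 equiv, THF, −100 °C) and Parham cyclisation of the covalent aryllithium onto the nitrile should then give ketimine 17, which is hydrolysed as in step 9 to 18. This fallback still passes through an aryl anion, so it answers the aryne-addition and retro-aldol risks more than the C3 proton-transfer risk.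

2. Step 10. Acid may add the freed 5- or 7-hydroxyl (or methanol or chloride) across the prenyl double bond, or cleavage of the three acetals may stall. Fallback setting out from 18: non-protic transacetalisation with TMSOTf and 2,2'-bipyridyl (MeCN, 0 °C to rt) should convert the three aryl MOM ethers into (2S)-2-[3-methoxy-4-(trimethylsilyloxy)phenyl]-6-(3-methylbut-2-en-1-yl)-5,7-bis(trimethylsilyloxy)-2,3-dihydro-4H-chromen-4-one F3, which neutral water should hydrolyse to target 19.

3. Step 4. Over-bromination of the very electron-rich ring or attack of the electrophilic bromine on the prenyl double bond may erode the monobromide. Fallback setting out from phenol 6 and using directed ortho-metalation instead of electrophilic halogenation: carbamoylation (ClCONEt2, NaH, THF) should give 3,5-bis(methoxymethoxy)-4-(3-methylbut-2-en-1-yl)phenyl diethylcarbamate F4. Carbamate-directed lithiation at the only remaining ring C–H type (s-BuLi, TMEDA, THF, −78 °C; TMSCl) should give 3,5-bis(methoxymethoxy)-4-(3-methylbut-2-en-1-yl)-2-(trimethylsilyl)phenyl diethylcarbamate F5. Reductive cleavage (LiAlH4, THF) should give 3,5-bis(methoxymethoxy)-4-(3-methylbut-2-en-1-yl)-2-(trimethylsilyl)phenol F6, and triflation (Tf2O, pyridine, CH2Cl2, 0 °C) rejoins the route at 10.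

## Further compounds

F1 | step 9 | (3R)-3-hydroxy-3-[3-methoxy-4-(methoxymethoxy)phenyl]propanenitrile | COCOc1ccc([C@H](O)CC#N)cc1OC
F2 | step 9 | (3S)-3-[2-bromo-3,5-bis(methoxymethoxy)-4-(3-methylbut-2-en-1-yl)phenoxy]-3-[3-methoxy-4-(methoxymethoxy)phenyl]propanenitrile | COCOc1ccc([C@@H](Oc2cc(OCOC)c(CC=C(C)C)c(OCOC)c2Br)CC#N)cc1OC
F3 | step 10 | (2S)-2-[3-methoxy-4-(trimethylsilyloxy)phenyl]-6-(3-methylbut-2-en-1-yl)-5,7-bis(trimethylsilyloxy)-2,3-dihydro-4H-chromen-4-one | C[Si](C)(C)Oc1ccc([C@@H]2CC(=O)c3c(cc(O[Si](C)(C)C)c(CC=C(C)C)c3O[Si](C)(C)C)O2)cc1OC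
F4 | step 4 | 3,5-bis(methoxymethoxy)-4-(3-methylbut-2-en-1-yl)phenyl diethylcarbamate | CCN(CC)C(=O)Oc1cc(OCOC)c(CC=C(C)C)c(OCOC)c1
F5 | step 4 | 3,5-bis(methoxymethoxy)-4-(3-methylbut-2-en-1-yl)-2-(trimethylsilyl)phenyl diethylcarbamate | CCN(CC)C(=O)Oc1cc(OCOC)c(CC=C(C)C)c(OCOC)c1[Si](C)(C)C
F6 | step 4 | 3,5-bis(methoxymethoxy)-4-(3-methylbut-2-en-1-yl)-2-(trimethylsilyl)phenol | COCOc1cc(O)c([Si](C)(C)C)c(OCOC)c1CC=C(C)C
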